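**Plan**

- Retrosynthesis: ring D is opened at C13–C16 (ketyl–alkyne closure of a C8 propargyl ketone); the C7 acid and the 2β-OH go back to the alkenes C6=C7 and C2=C3; C3 is taken back to a ketone.
- Enabling feature: ring A and the 19,20-δ-lactone form a 3-oxabicyclo[3.3.1]nonane sharing C4, C5 and C10, fused to ring B along C5–C10. With a C3 ketone, C4–C19 is a retro-Claisen bond and ring A a Diels–Alder retron, so C4–C19, C5–C10 and C1–C2 are cut in one event.
- This leaves ring C with a 2-silyloxy diene arm on C8 and a 2-(phenoxycarbonyloxymethyl)vinyl arm on C9; ring C is cut at C8–C15 (Sakurai), C8–C6 (Mukaiyama–Michael) and by a Robinson disconnection.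
- Forward order: ring C (steps 1–4), the three arms (5–13), rings B and A plus the lactone in one pot (14), ring A and C7 adjusted (15–19), ring D last (20–22).
- Stereochemistry: C9 from the organocatalyst; C8 by addition anti to the C9 arm; C5, C10 and C4 in the key step; C2 by exo hydroboration; C6 by equilibration; C13 by the bridge.

Key step: step 14

Remark: carbon atoms keep their gibberellane numbers (C1 to C20) in every intermediate.

**Route**

Step 1
Reactants: 1 methyl 4-oxobutanoate; 2 but-3-en-2-one
Product: 4 methyl 2-[(1S)-4-oxocyclohex-2-en-1-yl]acetate, via keto aldehyde 3 (not isolated)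
Conditions: (S)-2-[diphenyl(trimethylsilyloxy)methyl]pyrrolidine (10 mol%), ethyl 3,4-dihydroxybenzoate (20 mol%), neat, 4 °C; then p-MeC6H4SO3H·H2O (cat.), PhMe, 80 °C
Reagents that add atoms: none
Why: Organocatalytic Robinson annulation, in which the (S)-diarylprolinol ether shields one face of the E-enamine of 1 so that the Michael addition sets C9 as S, and acid-mediated aldol condensation then closes ring C.

Step 2
Reactants: 4 methyl 2-[(1S)-4-oxocyclohex-2-en-1-yl]acetate
Product: 5 trans silyl enol ether diester (C13 OSitBuMe2, C8 and C9 each carrying CH2CO2Me)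
Conditions: CH2=C(OMe)OSitBuMe2, MeCN, 55 °C
Reagents that add atoms: 1-(tert-butyldimethylsilyloxy)-1-methoxyethene, C=C(OC)O[Si](C)(C)C(C)(C)C
Why: Mukaiyama–Michael addition with silyl transfer brings C6 and C5 (the CH2CO2Me arm) to C8 and directly gives the regiodefined C13 silyl enol ether needed for re-oxidation, the C8 configuration being of no consequence here.

Step 3
Reactants: 5 trans silyl enol ether diester
Product: 6 dimethyl 2,2'-[(1S)-4-oxocyclohex-2-ene-1,2-diyl]diacetate
Conditions: Pd(OAc)2 (10 mol%), oxygen (1 atm), DMSO, 60 °C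
Reagents that add atoms: none
Why: Saegusa–Ito oxidation (palladium enolate, β-hydride elimination towards C8–H) regenerates the C14=C8 enone, which now carries the C6 arm, under non-basic conditions that leave the γ-stereocentre C9 untouched.

Step 4
Reactants: 6 dimethyl 2,2'-[(1S)-4-oxocyclohex-2-ene-1,2-diyl]diacetate
Product: 7 dimethyl 2,2'-[(1R,2S)-1-allyl-5-oxocyclohexane-1,2-diyl]diacetate
Conditions: allylSiMe3, TiCl4, CH2Cl2, -78 °C
Reagents that add atoms: allyltrimethylsilane, C=CC[Si](C)(C)C
Why: Hosomi–Sakurai conjugate allylation of the β,β-disubstituted enone creates the C8 quaternary centre by axial attack anti to the C9 side chain, which leaves the two CH2CO2Me arms cis and the allyl group (C15–C17) trans to the C9 arm.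

Step 5
Reactants: 7 dimethyl 2,2'-[(1R,2S)-1-allyl-5-oxocyclohexane-1,2-diyl]diacetate
Product: 9 keto aldehyde diester (C8–CH2CHO), via secondary ozonide 8 (not isolated)
Conditions: ozone, CH2Cl2, -78 °C; then PPh3, -78 °C to rt
Reagents that add atoms: ozone, [O-][O+]=O
Why: Ozonolysis of the only alkene with reductive work-up gives the aldehyde at C16 on the C15 methylene.

Step 6
Reactants: 9 keto aldehyde diester
Product: 10 bis(1,3-dioxolane) diester (C13 ketal, C16 acetal)
Conditions: Me3SiOCH2CH2OSiMe3 (2.5 equiv), Me3SiOTf (5 mol%), CH2Cl2, -78 to -20 °C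
Reagents that add atoms: 1,2-bis(trimethylsilyloxy)ethane, C[Si](C)(C)OCCO[Si](C)(C)C
Why: Noyori acetalisation masks the C13 ketone and the C16 aldehyde at low temperature without touching the two methyl esters.

Step 7
Reactants: 10 bis(1,3-dioxolane) diester
Product: 11 bis(1,3-dioxolane) dialdehyde (C8–CH2CHO and C9–CH2CHO)
Conditions: iBu2AlH (2.2 equiv), PhMe, -78 °C; aq. KNaC4H4O6 work-up
Reagents that add atoms: none
Why: Low-temperature ester reduction stops at the tetrahedral aluminium hemiacetals, which release both aldehydes on work-up.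

Step 8
Reactants: 11 bis(1,3-dioxolane) dialdehyde
Product: 12 mono-enal (C9 arm C(=CH2)CHO, C8 arm CH2CHO)
Conditions: CH2=NMe2+ I- (1.05 equiv), Et3N, CH2Cl2, 0 °C to rt
Reagents that add atoms: N,N-dimethylmethyleneiminium iodide, C=[N+](C)C.[I-]
Why: Eschenmoser methylenation (Mannich reaction, then β-elimination) should occur faster at the α-CH2 next to the tertiary C9 (C10) than at the neopentyl α-CH2 next to the quaternary C8 (C6), and the tertiary-amine base at low temperature disfavours aldol closure of the 1,6-dialdehyde.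

Step 9
Reactants: 12 mono-enal
Product: 13 allylic alcohol aldehyde (C9 arm C(=CH2)CH2OH, C8 arm CH2CHO)
Conditions: NaBH4, CeCl3·7H2O, EtOH/H2O, -15 °C
Reagents that add atoms: none
Why: Luche-type chemoselective reduction, in which the saturated aldehyde is masked in situ as its hydrate or hemiacetal while the conjugated aldehyde is reduced 1,2 to the C20 alcohol.

Step 10
Reactants: 13 allylic alcohol aldehyde
Product: 14 allylic alcohol enal (C8 arm C(=CH2)CHO, C9 arm C(=CH2)CH2OH)
Conditions: CH2=NMe2+ I- (3 equiv), Et3N, CH2Cl2, 40 °C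
Reagents that add atoms: N,N-dimethylmethyleneiminium iodide, C=[N+](C)C.[I-]
Why: A second Eschenmoser methylenation, now at the neopentyl C6 position under more forcing conditions, installs C7 as the exocyclic methylene and is run before the carbonate is made so that liberated dimethylamine cannot cleave it.

Step 11
Reactants: 14 allylic alcohol enal
Product: 15 phenyl carbonate enal (C20–O–CO–OPh)
Conditions: PhOCOCl, pyridine, CH2Cl2, 0 °C
Reagents that add atoms: phenyl chloroformate, O=C(Cl)Oc1ccccc1
Why: Acylation of the primary allylic alcohol places C19 as an aryl carbonate on the C20 oxygen, the tether for the later acyl transfer.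

Step 12
Reactants: 15 phenyl carbonate enal
Product: 16 dienone carbonate (C8 arm C(=CH2)–CH=C(Me)–C(O)Me, E)
Conditions: Ph3P=C(Me)C(O)Me, PhMe, 90 °C
Reagents that add atoms: 3-(triphenylphosphoranylidene)butan-2-one, CC(=O)C(C)=P(c1ccccc1)(c1ccccc1)c1ccccc1
Why: Wittig olefination with the acyl-stabilised ylide gives the E-configured trisubstituted C5=C4 enone and brings in C4, C18, C3 and C2.

Step 13
Reactants: 16 dienone carbonate
Product: 17 silyloxy triene carbonate (C2=C3(OSiiPr3)–C4(Me)=C5)
Conditions: iPr3SiOTf, Et3N, CH2Cl2, -78 to 0 °C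
Reagents that add atoms: triisopropylsilyl trifluoromethanesulfonate, CC(C)[Si](C(C)C)(C(C)C)OS(=O)(=O)C(F)(F)F
Why: Soft enolisation can only take place at the C2 methyl group, since C4 carries no hydrogen, and gives the cross-conjugated 2-silyloxy diene.

Step 14
Reactants: 17 silyloxy triene carbonate
Product: 19 tetracyclic keto lactone (19,20-lactone; C3 ketone; C6=C7 methylene), via Diels–Alder adduct 18 (not isolated)
Conditions: PhMe (0.01 M), 2,6-di-tert-butyl-4-methylphenol (cat.), sealed tube, 190 °C; then cool, Bu4NF, THF, 0 °C to rt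
Reagents that add atoms: none
Why: On heating, the 2-silyloxy diene C2=C3(OSi)–C4(Me)=C5 on the C8 arm adds to the 1,1-disubstituted alkene C10=C1 on the C9 arm in a type 1 intramolecular Diels–Alder reaction (three-atom tether C6–C8–C9), which forms C5–C10 and C1–C2; fluoride then frees the C3–C4 enolate, which attacks the phenyl carbonate on the 1,3-diaxial C20 oxygen (Baker–Venkataraman-type O-to-C acyl transfer, loss of phenoxide) and forms C4–C19. Closest known types: intramolecular Diels–Alder reactions of 1,6,8-nonatrienes that give angularly substituted hydrindanes, and C-acylation of fluoride-generated enolates by carbonates. Ring closures: ring A by the [4+2] cycloaddition, ring B as the five-membered tether ring of the same event, the δ-lactone by 6-exo-trig addition–elimination at the carbonate carbon. Stereocentres: C5 and C10 arise suprafacially from the E-diene and the alkene, with the trans relation of H-5 and C-20 set by the anti transition state in which the bulky tether carbon C9 avoids the C4 methyl group and the small C20 arm sits endo, and with the sense relative to ring C set by the cis arms on C8 and C9 and by H-9 eclipsing C10=C1 (allylic strain); C4 is set by the tether, since C19 can only arrive on the face that carries C20. The step needs anti over syn cycloaddition and C- over O-acylation: the first should be secured by the C4 methyl group, the second by ring size (six-membered lactone against an eight-membered enol carbonate) and by the irreversible loss of phenoxide.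

Step 15
Reactants: 19 tetracyclic keto lactone
Product: 20 C2=C3 enol triflate
Conditions: KN(SiMe3)2, THF, -78 °C; then PhNTf2
Reagents that add atoms: N-phenylbis(trifluoromethanesulfonimide), O=S(=O)(N(c1ccccc1)S(=O)(=O)C(F)(F)F)C(F)(F)F
Why: Kinetic deprotonation of the C3 ketone is possible only at C2, because C4 is quaternary, and O-sulfonylation of the potassium enolate gives the enol triflate.

Step 16
Reactants: 20 C2=C3 enol triflate
Product: 21 2,3-alkene (C2=C3 in ring A, C6=C7 exocyclic)
Conditions: Pd(OAc)2 (5 mol%), PPh3, HCO2H, Bu3N, DMF, 60 °C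
Reagents that add atoms: none
Why: Palladium-catalysed formate reduction of the enol triflate (oxidative addition to zerovalent palladium, hydride transfer from formate, reductive elimination) removes the C3 oxygen and leaves the ring A alkene.

Step 17
Reactants: 21 2,3-alkene
Product: 23 6-epi 2β,7-diol, via bis(borane) adduct 22 (not isolated)
Conditions: 9-BBN (4 equiv), THF, 0 to 60 °C; then 30% H2O2, aq. NaOAc, 0 °C to rt
Reagents that add atoms: hydrogen peroxide, OO
Why: Hydroboration–oxidation in which boron adds to C7 of the exocyclic alkene and to C2 of the ring A alkene (C3 is neopentyl), in ring A from the exo face opposite the lactone bridge, which sets the 2β-hydroxyl group, while the C6 configuration formed here is corrected in step 18.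

Step 18
Reactants: 23 6-epi 2β,7-diol
Product: 25 7-aldehyde of natural C6 configuration, via 6-epi aldehyde 24 (not isolated)
Conditions: 2,2,6,6-tetramethylpiperidin-1-oxyl (10 mol%), PhI(OAc)2, CH2Cl2, rt; then DBU, rt
Reagents that add atoms: none
Why: Oxoammonium oxidation is selective for the primary alcohol over the secondary C2 alcohol, and base equilibration of the α-stereocentre should place the formyl group cis to H-5 and trans to the quaternary C4, which is the natural C6 configuration whichever face was hydroborated.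

Step 19
Reactants: 25 7-aldehyde of natural C6 configuration
Product: 26 7-carboxylic acid
Conditions: NaClO2, NaH2PO4, 2-methyl-2-butene, tBuOH/H2O, 0 °C to rt
Reagents that add atoms: sodium chlorite, [Na+].[O-]Cl=O
Why: Pinnick oxidation converts the aldehyde into the C7 acid under buffered conditions that do not epimerise C6 or touch the acetals.

Step 20
Reactants: 26 7-carboxylic acid
Product: 27 keto aldehyde acid (C13 ketone, C15H2–C16HO)
Conditions: 1 M HCl, THF, rt
Reagents that add atoms: water, O
Why: Acid hydrolysis of the two dioxolanes releases the C13 ketone and the C16 aldehyde, the trans relation of 2β-OH and C19 excluding translactonisation.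

Step 21
Reactants: 27 keto aldehyde acid
Product: 28 alkynyl ketone acid (C8–CH2–C≡CH)
Conditions: MeC(O)C(N2)P(O)(OMe)2, K2CO3, MeOH, 0 °C to rt
Reagents that add atoms: dimethyl (1-diazo-2-oxopropyl)phosphonate, CC(=O)C(=[N+]=[N-])P(=O)(OC)OC
Why: Ohira–Bestmann homologation converts the aldehyde into the terminal alkyne (C16≡C17) while the ketone and the hindered lactone do not react.

Step 22
Reactants: 28 alkynyl ketone acid
Product: 29 target gibberellin (number 98 of the gibberellin A series)
Conditions: SmI2 (5 equiv), HMPA, tBuOH, THF, 0 °C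
Reagents that add atoms: none
Why: Ketyl–alkyne reductive cyclisation with divalent samarium (5-exo-dig) forms C13–C16, the exocyclic methylene and the tertiary alcohol at once, the C13 configuration being dictated by the one-carbon bridge C14.

**Compound list**

1 | methyl 4-oxobutanoate | COC(=O)CCC=O | starting material
2 | but-3-en-2-one | CC(=O)C=C | starting material
3 | methyl (3S)-3-formyl-6-oxoheptanoate | CC(=O)CC[C@H](C=O)CC(=O)OC | intermediate
4 | methyl 2-[(1S)-4-oxocyclohex-2-en-1-yl]acetate | C1=CC(=O)CC[C@H]1CC(=O)OC | intermediate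
5 | dimethyl 2,2'-[(1S,2S)-4-(tert-butyldimethylsilyloxy)cyclohex-3-ene-1,2-diyl]diacetate (arms trans) | COC(=O)C[C@@H]1C=C(O[Si](C)(C)C(C)(C)C)CC[C@H]1CC(=O)OC | intermediate
6 | dimethyl 2,2'-[(1S)-4-oxocyclohex-2-ene-1,2-diyl]diacetate | COC(=O)CC1=CC(=O)CC[C@H]1CC(=O)OC | intermediate
7 | dimethyl 2,2'-[(1R,2S)-1-allyl-5-oxocyclohexane-1,2-diyl]diacetate (CH2CO2Me arms cis) | C=CC[C@]1(CC(=O)OC)CC(=O)CC[C@H]1CC(=O)OC | intermediate
8 | secondary ozonide of 7 (1,2,4-trioxolan-3-ylmethyl in place of allyl) | C1OC(C[C@]2(CC(=O)OC)CC(=O)CC[C@H]2CC(=O)OC)OO1 | intermediate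
9 | keto aldehyde diester (7 with CH2CHO in place of allyl) | O=CC[C@]1(CC(=O)OC)CC(=O)CC[C@H]1CC(=O)OC | intermediate
10 | bis(1,3-dioxolane) diester (C13 ketal, C16 acetal) | C1COC(O1)C[C@]2(CC(=O)OC)CC3(OCCO3)CC[C@H]2CC(=O)OC | intermediate
11 | bis(1,3-dioxolane) dialdehyde (both arms CH2CHO) | C1COC(O1)C[C@]2(CC=O)CC3(OCCO3)CC[C@H]2CC=O | intermediate
12 | mono-enal (C9 arm C(=CH2)CHO, C8 arm CH2CHO) | C1COC(O1)C[C@]2(CC=O)CC3(OCCO3)CC[C@H]2C(=C)C=O | intermediate
13 | allylic alcohol aldehyde (C9 arm C(=CH2)CH2OH, C8 arm CH2CHO) | C1COC(O1)C[C@]2(CC=O)CC3(OCCO3)CC[C@H]2C(=C)CO | intermediate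
14 | allylic alcohol enal (C8 arm C(=CH2)CHO, C9 arm C(=CH2)CH2OH) | C1COC(O1)C[C@]2(C(=C)C=O)CC3(OCCO3)CC[C@H]2C(=C)CO | intermediate
15 | phenyl carbonate of 14 | C1COC(O1)C[C@]2(C(=C)C=O)CC3(OCCO3)CC[C@H]2C(=C)COC(=O)Oc4ccccc4 | intermediate
16 | dienone carbonate (C8 arm C(=CH2)–CH=C(Me)–C(O)Me, E-configured C5=C4) | C1COC(O1)C[C@]2(C(=C)/C=C(\C)C(C)=O)CC3(OCCO3)CC[C@H]2C(=C)COC(=O)Oc4ccccc4 | intermediate
17 | triisopropylsilyl dienol ether of 16 (C2=C3(OSi)–C4(Me)=C5) | C1COC(O1)C[C@]2(C(=C)/C=C(\C)C(=C)O[Si](C(C)C)(C(C)C)C(C)C)CC3(OCCO3)CC[C@H]2C(=C)COC(=O)Oc4ccccc4 | intermediate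
18 | Diels–Alder adduct (rings A, B, C; C3 silyl enol ether; C10 carrying CH2OCO2Ph; H-5 and C-20 trans) | C1COC(O1)C[C@]23CC4(OCCO4)CC[C@H]2[C@]1(COC(=O)Oc5ccccc5)CCC(O[Si](C(C)C)(C(C)C)C(C)C)=C(C)[C@H]1C3=C | intermediate
19 | tetracyclic keto lactone (19,20-lactone; C3 ketone; C6=C7 methylene) | C1COC(O1)C[C@]23CC4(OCCO4)CC[C@H]2[C@]12COC(=O)[C@](C)(C(=O)CC1)[C@H]2C3=C | intermediate
20 | C2=C3 enol triflate of 19 | C1COC(O1)C[C@]23CC4(OCCO4)CC[C@H]2[C@]12COC(=O)[C@](C)(C(OS(=O)(=O)C(F)(F)F)=CC1)[C@H]2C3=C | intermediate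
21 | 2,3-alkene (C2=C3 in ring A, C6=C7 exocyclic) | C1COC(O1)C[C@]23CC4(OCCO4)CC[C@H]2[C@]12COC(=O)[C@](C)(C=CC1)[C@H]2C3=C | intermediate
22 | C2,C7-bis(9-borabicyclo[3.3.1]nonan-9-yl) adduct of 21 | C1COC(O1)C[C@]23CC4(OCCO4)CC[C@H]2[C@]12COC(=O)[C@](C)(C[C@@H](B5C6CCCC5CCC6)C1)[C@H]2[C@H]3CB5C6CCCC5CCC6 | intermediate
23 | 6-epi 2β,7-diol | C1COC(O1)C[C@]23CC4(OCCO4)CC[C@H]2[C@]12COC(=O)[C@](C)(C[C@@H](O)C1)[C@H]2[C@H]3CO | intermediate
24 | 6-epi 7-aldehyde | C1COC(O1)C[C@]23CC4(OCCO4)CC[C@H]2[C@]12COC(=O)[C@](C)(C[C@@H](O)C1)[C@H]2[C@H]3C=O | intermediate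
25 | 7-aldehyde of natural C6 configuration | C1COC(O1)C[C@]23CC4(OCCO4)CC[C@H]2[C@]12COC(=O)[C@](C)(C[C@@H](O)C1)[C@H]2[C@@H]3C=O | intermediate
26 | 7-carboxylic acid (C13 ketal and C16 acetal still in place) | C1COC(O1)C[C@]23CC4(OCCO4)CC[C@H]2[C@]12COC(=O)[C@](C)(C[C@@H](O)C1)[C@H]2[C@@H]3C(=O)O | intermediate
27 | keto aldehyde acid (C13 ketone, C8–CH2CHO) | O=CC[C@]23CC(=O)CC[C@H]2[C@]12COC(=O)[C@](C)(C[C@@H](O)C1)[C@H]2[C@@H]3C(=O)O | intermediate
28 | alkynyl ketone acid (C13 ketone, C8–CH2C≡CH) | C#CC[C@]23CC(=O)CC[C@H]2[C@]12COC(=O)[C@](C)(C[C@@H](O)C1)[C@H]2[C@@H]3C(=O)O | intermediate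
29 | target gibberellin, number 98 of the gibberellin A series: ent-2α,13,20-trihydroxygibberell-16-ene-7,19-dioic acid 19,20-lactone (2β,13-dihydroxy; 19,20-δ-lactone; 7-carboxylic acid) | C=C1C[C@]23C[C@@]1(O)CC[C@H]2[C@]12COC(=O)[C@](C)(C[C@@H](O)C1)[C@H]2[C@@H]3C(=O)O | target

**Step count and risks**

Total step count: 22. Longest linear sequence: 22 steps, from compounds 1 and 2 to compound 29; everything else enters as a commercial reagent.

Step 14. The unactivated 1,1-disubstituted alkene may add too slowly, so that the silyl dienol ether is lost by hydrolysis or by a 1,5-hydrogen shift from the C18 methyl group, or the anti/syn and facial selectivity of the cycloaddition may be insufficient. The fallback moves the activation onto the dienophile and separates the two bond formations. From 16, K2CO3 in MeOH removes the carbonate to give dienone alcohol F1. MnO2 oxidises the allylic alcohol to the 2-substituted acrolein, dienone enal F2. iPr3SiOTf and Et3N give silyloxy triene enal F3. The activated dienophile should now cyclise with Me2AlCl at -78 °C through the same anti transition state (carbonyl endo) to adduct aldehyde F4. NaBH4 in MeOH reduces the angular aldehyde to adduct alcohol F5. PhOCOCl and pyridine give 18, isolated this time, and Bu4NF then gives 19, where the route is rejoined.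

Step 8. The site selectivity of the first methylenation between the two CH2CHO arms may erode, or the 1,6-dialdehyde may close by an aldol or Michael reaction. The fallback differentiates the arms at the carbonyl group instead of at the α-carbon. From 11, an excess of CH2=NMe2+ I- with Et3N at 40 °C methylenates both arms to bis-enal F6. One equivalent of LiAlH(OtBu)3 at -78 °C should then reduce the less hindered enal on the C9 arm in preference to the enal on the quaternary C8. This gives 14 directly, where the route is rejoined.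

Step 22. The ketyl may be protonated or over-reduced before it cyclises, and the free acid consumes reductant. The fallback closes ring D by polar chemistry. From 27, an intramolecular crossed benzoin reaction (3-benzyl-5-(2-hydroxyethyl)-4-methylthiazolium chloride, Et3N, EtOH, 60 °C) gives α-ketol 17-nor-16-ketone F7, in which C16 of the aldehyde has added to the C13 ketone. Wittig methylenation with an excess of Ph3P=CH2 in THF then gives 29.

Further compounds
F1 | step 14 | dienone alcohol (16 with C20–OH free) | C1COC(O1)C[C@]2(C(=C)/C=C(\C)C(C)=O)CC3(OCCO3)CC[C@H]2C(=C)CO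
F2 | step 14 | dienone enal (C9 arm C(=CH2)CHO) | C1COC(O1)C[C@]2(C(=C)/C=C(\C)C(C)=O)CC3(OCCO3)CC[C@H]2C(=C)C=O
F3 | step 14 | silyloxy triene enal | C1COC(O1)C[C@]2(C(=C)/C=C(\C)C(=C)O[Si](C(C)C)(C(C)C)C(C)C)CC3(OCCO3)CC[C@H]2C(=C)C=O
F4 | step 14 | adduct aldehyde (18 with CHO at C10 in place of CH2OCO2Ph) | C1COC(O1)C[C@]23CC4(OCCO4)CC[C@H]2[C@]1(C=O)CCC(O[Si](C(C)C)(C(C)C)C(C)C)=C(C)[C@H]1C3=C
F5 | step 14 | adduct alcohol (18 with CH2OH at C10) | C1COC(O1)C[C@]23CC4(OCCO4)CC[C@H]2[C@]1(CO)CCC(O[Si](C(C)C)(C(C)C)C(C)C)=C(C)[C@H]1C3=C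
F6 | step 8 | bis-enal (both arms C(=CH2)CHO) | C1COC(O1)C[C@]2(C(=C)C=O)CC3(OCCO3)CC[C@H]2C(=C)C=O
F7 | step 22 | 17-nor-16-ketone (α-ketol: C13–OH, C16 ketone) | O=C1C[C@]23C[C@@]1(O)CC[C@H]2[C@]12COC(=O)[C@](C)(C[C@@H](O)C1)[C@H]2[C@@H]3C(=O)O
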